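**Retrosynthetic overview**

1. Target 33 comes from global desilylation of 32. Its exocyclic (Z)-enal is built on ring ketone 28 through a C=CBr2 group (methyl at the less hindered bromide, then formyl), and 28 comes from a secondary nitro group by a Nef reaction.
2. The side chain is attached by B-alkyl Suzuki–Miyaura coupling of the 9-BBN adduct of ring vinyl compound 13 with (E,E)-vinyl iodide 24. Iodide 24 is made from 3-methylbut-2-enal by asymmetric propargylation and two Zr-catalysed carboalumination/iodination stages joined by a Negishi coupling.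
3. The cyclohexane, the only ring, is formed in one operation by a formal [3+3] annulation of methyl 2-methylacetoacetate 6 (C2 and C4 as donors) with (E)-2-nitroallyl acetate 5 (C3 and C1 as acceptors). This makes the CH(side chain)–C(quaternary) bond and the ring CH2–CH2 bond and sets the two stereocentres on the first of these bonds.
4. Enabling feature: in the cyclohexane the alkylidene-bearing carbon and the C(CH3)OH carbon are 1,4-related, each the middle atom of a three-carbon unit (CH–C–CH2 and CH2–C–C quaternary). A nitro group on the first (latent C=O, then C=C) and a carbonyl on the second (latent carbinol) turn the four flanking ring atoms into two acceptor and two donor sites.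
5. The ring carbinol is set by substrate-controlled MeCeCl2 addition, the side-chain carbinol by catalyst control, and the chain alkenes by syn-carboalumination.

Key step: step 4

Remark (assumption): the sense of induction of the organocatalyst in step 10 is assigned by analogy with simple substrates; the antipodal catalyst is used if it proves opposite. In step 4 whichever thiourea enantiomer delivers the drawn product is taken.
Remark (assumption): the nitro-bearing ring carbon in 8–26 is epimerisable and without consequence; it is drawn trans to the neighbouring side chain.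

**Route**

Step 1
Reactants: 1 4-[tert-butyl(dimethyl)silyl]oxybutanal
Product: 3 tert-butyl(dimethyl){[(4E)-5-nitropent-4-en-1-yl]oxy}silane, via nitro alcohol 2 (not isolated)
Conditions: MeNO2, KOt-Bu (10 mol %), THF/t-BuOH, 0 °C; then (CF3CO)2O, Et3N, CH2Cl2, −10 °C
Reagents that add atoms: nitromethane, C[N+](=O)[O-]
Why: Henry addition followed by E1cB dehydration of the trifluoroacetate should give the conjugated nitroalkene as the thermodynamically favoured E isomer, with the silyl ether untouched.

Step 2
Reactants: 3 tert-butyl(dimethyl){[(4E)-5-nitropent-4-en-1-yl]oxy}silane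
Product: 4 (2E)-6-[tert-butyl(dimethyl)silyl]oxy-2-nitrohex-2-en-1-ol
Conditions: 37% aq. HCHO, imidazole (1 equiv), anthranilic acid (10 mol %), THF, rt
Reagents that add atoms: formaldehyde, C=O
Why: Morita–Baylis–Hillman-type hydroxymethylation of a nitroalkene (imidazole adds to the β-carbon, the nitronate traps formaldehyde, imidazole is expelled) should give the (E)-2-nitroallyl alcohol.

Step 3
Reactants: 4 (2E)-6-[tert-butyl(dimethyl)silyl]oxy-2-nitrohex-2-en-1-ol
Product: 5 (2E)-6-[tert-butyl(dimethyl)silyl]oxy-2-nitrohex-2-en-1-yl acetate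
Conditions: Ac2O, pyridine, CH2Cl2, 0 °C
Reagents that add atoms: acetic anhydride, CC(=O)OC(C)=O
Why: Simple O-acetylation of the primary alcohol should give the (E)-2-nitroallyl acetate, a known class of 1,3-bis-electrophile.

Step 4
Reactants: 5 (2E)-6-[tert-butyl(dimethyl)silyl]oxy-2-nitrohex-2-en-1-yl acetate; 6 methyl 2-methyl-3-oxobutanoate
Product: 8 methyl (1R,2R,3R)-2-{3-[tert-butyl(dimethyl)silyl]oxypropyl}-1-methyl-3-nitro-6-oxocyclohexane-1-carboxylate, via nitroallyl ketoester 7 (not isolated)
Conditions: 1-[3,5-bis(trifluoromethyl)phenyl]-3-[trans-2-(dimethylamino)cyclohexyl]thiourea (10 mol %, enantiomer that gives (2R,3R)-7), K2CO3 (1.2 equiv), toluene, −20 °C; then DBU (0.3 equiv), 0 °C to rt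
Reagents that add atoms: none
Why: The thiourea–tertiary amine catalyst binds the nitro group and the Z-enolate of 6 and delivers C2 of 6, its only acidic carbon, to the substituted alkene terminus of 5 (Michael addition); E1cB loss of acetate from the nitronate gives 7, and DBU then enolises the methyl ketone, whose carbon adds to the new terminal nitroalkene to close the cyclohexanone. The closest known reaction type is the formal [3+3] α,α′-annulation of ketone donors with 2-nitroallyl esters (Michael addition/elimination followed by a second Michael addition), including organocatalytic asymmetric versions with (E)-2-nitroallyl acetates. The ring closes by a 6-(enolendo)-endo-trig Michael addition. The tertiary centre is set by catalyst-controlled facial attack on the hydrogen-bonded nitroalkene and the quaternary centre by the synclinal approach of the doubly coordinated enolate (nitro group over the enolate oxygens, alkene hydrogen between methyl and ester), which should place the side chain cis to the C-methyl and trans to the ester; the nitro-bearing carbon is epimerisable and irrelevant. Regiochemistry is secured because 6 has a single acidic C–H for the first, intermolecular addition and only the former CH2OAc carbon remains as acceptor for the methyl ketone; the quaternary neighbour shields the intermediate nitroalkene from a second intermolecular addition, and C- over O-cyclisation follows from the reversibility of oxa-Michael addition to nitroalkenes.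

Step 5
Reactants: 8 methyl (1R,2R,3R)-2-{3-[tert-butyl(dimethyl)silyl]oxypropyl}-1-methyl-3-nitro-6-oxocyclohexane-1-carboxylate
Product: 9 methyl (1R,2R,5R,6R)-6-{3-[tert-butyl(dimethyl)silyl]oxypropyl}-2-hydroxy-1,2-dimethyl-5-nitrocyclohexane-1-carboxylate
Conditions: MeLi (3.5 equiv), CeCl3 (3.5 equiv), THF, −78 °C; aq. NH4Cl
Reagents that add atoms: methyllithium, [Li]C
Why: Organocerium 1,2-addition to a hindered, enolisable ketone should proceed with the nitro group masked as its nitronate and the neopentyl ester intact, the methyl entering on the ring face opposite the C-methyl of the adjacent quaternary carbon and the side chain (axial attack anti to the axial α-methyl), so that OH ends cis to that methyl.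

Step 6
Reactants: 9 the tertiary alcohol from step 5
Product: 10 methyl (1R,2R,5R,6R)-6-{3-[tert-butyl(dimethyl)silyl]oxypropyl}-1,2-dimethyl-5-nitro-2-(triethylsilyloxy)cyclohexane-1-carboxylate
Conditions: Et3SiOTf, 2,6-lutidine, CH2Cl2, −78 to 0 °C
Reagents that add atoms: triethylsilyl trifluoromethanesulfonate, CC[Si](CC)(CC)OS(=O)(=O)C(F)(F)F
Why: Silyl triflate silylation is the standard way to cap a hindered tertiary alcohol and removes the retro-aldol and phosphonium-activation pathways of later steps; any silyl nitronate reverts to the nitro compound on work-up.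

Step 7
Reactants: 10 the triethylsilyl ether from step 6
Product: 11 primary alcohol (CO2Me of 10 reduced to CH2OH; ring stereocentres as in 10)
Conditions: i-Bu2AlH (4 equiv), CH2Cl2, −78 to −20 °C; aq. Rochelle salt
Reagents that add atoms: none
Why: Hydride reduction of the ester by i-Bu2AlH should give the neopentyl alcohol, while the nitro group is only deprotonated to an aluminium nitronate and returns on work-up.

Step 8
Reactants: 11 the primary alcohol from step 7
Product: 12 aldehyde (CH2OH of 11 oxidised to CHO)
Conditions: Dess–Martin periodinane, NaHCO3, CH2Cl2, 0 °C to rt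
Reagents that add atoms: none
Why: Dess–Martin oxidation under buffered neutral conditions should give the aldehyde, which has no α-hydrogen and so cannot epimerise.

Step 9
Reactants: 12 the aldehyde from step 8
Product: 13 vinyl compound (CHO of 12 converted to CH=CH2)
Conditions: Ph3PCH3Br, KN(SiMe3)2 (2.5 equiv of ylide), THF, 0 °C to rt
Reagents that add atoms: methyltriphenylphosphonium bromide, C[P+](c1ccccc1)(c1ccccc1)c1ccccc1.[Br-]
Why: Wittig methylenation of a non-enolisable aldehyde should be clean; the excess ylide covers reversible nitronate formation and the silylated carbinol cannot fragment.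

Step 10
Reactants: 14 3-methylbut-2-enal
Product: 15 (4R)-2-methylhept-2-en-6-yn-4-ol
Conditions: allenylboronic acid pinacol ester, (R)-3,3′-bis(2,4,6-triisopropylphenyl)-1,1′-binaphthyl-2,2′-diyl hydrogen phosphate (10 mol %), 4 Å molecular sieves, toluene, 0 °C
Reagents that add atoms: 4,4,5,5-tetramethyl-2-(propa-1,2-dien-1-yl)-1,3,2-dioxaborolane, C=C=CB1OC(C)(C)C(C)(C)O1
Why: Chiral phosphoric acid-catalysed propargylation of an aldehyde with an allenylboronate proceeds through a closed six-membered transition state in which the catalyst selects the aldehyde face, setting the (R)-carbinol.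

Step 11
Reactants: 15 (4R)-2-methylhept-2-en-6-yn-4-ol
Product: 16 tert-butyl(dimethyl){[(4R)-2-methylhept-2-en-6-yn-4-yl]oxy}silane
Conditions: t-BuMe2SiCl, imidazole, DMF, rt
Reagents that add atoms: tert-butyl(chloro)dimethylsilane, CC(C)(C)[Si](C)(C)Cl
Why: Standard silylation of a secondary alcohol; the protecting group is needed for the organoaluminium and organolithium steps.

Step 12
Reactants: 16 tert-butyl(dimethyl){[(4R)-2-methylhept-2-en-6-yn-4-yl]oxy}silane
Product: 18 tert-butyl{[(4R,6E)-7-iodo-2,6-dimethylhepta-2,6-dien-4-yl]oxy}dimethylsilane, via alkenylalane 17 (not isolated)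
Conditions: Me3Al (3 equiv), Cp2ZrCl2 (25 mol %), CH2Cl2, 0 °C to rt; then I2, THF, −30 to 0 °C
Reagents that add atoms: trimethylaluminium, C[Al](C)C; iodine, II
Why: Zr-catalysed syn-carboalumination of the terminal alkyne (methyl to the internal carbon, aluminium to the terminus) and iodinolysis with retention should give the (E)-vinyl iodide; the trisubstituted alkene is inert.

Step 13
Reactants: 18 the vinyl iodide from step 12; 19 (4-bromobut-1-yn-1-yl)trimethylsilane
Product: 21 tert-butyl{[(4R,6E)-2,6-dimethyl-11-(trimethylsilyl)undeca-2,6-dien-10-yn-4-yl]oxy}dimethylsilane, via organozinc bromide 20 (not isolated)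
Conditions: 19, Zn dust, I2 (5 mol %), DMA, 80 °C; then 18, Pd(PPh3)4 (5 mol %), THF, rt to 50 °C
Reagents that add atoms: none
Why: Negishi coupling of a primary alkylzinc halide with a vinyl iodide proceeds with retention of alkene geometry and is the classical homologation for 1,5-diene terpenoid chains.

Step 14
Reactants: 21 the silylated enyne from step 13
Product: 22 tert-butyl{[(4R,6E)-2,6-dimethylundeca-2,6-dien-10-yn-4-yl]oxy}dimethylsilane
Conditions: K2CO3 (cat.), MeOH, rt
Reagents that add atoms: none
Why: Methanolysis removes the alkynyl trimethylsilyl group selectively; the secondary silyl ether is stable to these conditions.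

Step 15
Reactants: 22 the terminal enyne from step 14
Product: 24 tert-butyl{[(4R,6E,10E)-11-iodo-2,6,10-trimethylundeca-2,6,10-trien-4-yl]oxy}dimethylsilane, via alkenylalane 23 (not isolated)
Conditions: Me3Al (3 equiv), Cp2ZrCl2 (25 mol %), CH2Cl2, 0 °C to rt; then I2, THF, −30 to 0 °C
Reagents that add atoms: trimethylaluminium, C[Al](C)C; iodine, II
Why: A second syn-carboalumination/iodinolysis should set the second (E)-trisubstituted alkene, as in step 12.

Step 16
Reactants: 13 the vinyl compound from step 9; 24 the (E,E)-vinyl iodide from step 15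
Product: 26 coupled nitro compound (ring of 13 carrying the full silylated side chain), via B-alkyl-9-BBN 25 (not isolated)
Conditions: 13, 9-BBN, THF, rt to 40 °C; then 24, Pd(dppf)Cl2 (5 mol %), AsPh3, Cs2CO3, DMF/H2O, rt
Reagents that add atoms: none
Why: Anti-Markovnikov hydroboration of the only alkene of 13 and B-alkyl Suzuki–Miyaura coupling with retention of the vinyl iodide geometry should join ring and chain; the nitro group, present as its nitronate, is not expected to compete with transmetalation.

Step 17
Reactants: 26 the coupled nitro compound from step 16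
Product: 28 ring ketone (C=O in place of CH–NO2), via sodium nitronate 27 (not isolated)
Conditions: NaOMe, MeOH, 0 °C; then aq. TiCl3 (4 equiv), NH4OAc buffer (pH about 6), THF, rt
Reagents that add atoms: water, O
Why: The reductive TiCl3 variant of the Nef reaction takes the nitronate through the oxime and imine to the ketone without any oxidant, so the three trisubstituted alkenes survive, and the buffer protects the silyl ethers.

Step 18
Reactants: 28 the ring ketone from step 17
Product: 29 1,1-dibromoalkene (C=CBr2 in place of C=O)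
Conditions: CBr4, P(NMe2)3, THF, −20 °C to rt
Reagents that add atoms: carbon tetrabromide, BrC(Br)(Br)Br
Why: Ramirez-type dibromomethylenation with the aminophosphorus ylide is reactive enough for ketones and is essentially non-basic, so the adjacent ring CH should not epimerise.

Step 19
Reactants: 29 the 1,1-dibromoalkene from step 18
Product: 30 (Z)-1-bromoethylidene compound (C=C(CH3)Br with Br cis to the ring CH that carries the side arm)
Conditions: MeZnCl (1.2 equiv), PdCl2(DPEphos) (5 mol %), THF, 0 °C to rt
Reagents that add atoms: methylzinc chloride, C[Zn]Cl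
Why: Pd-catalysed selective mono-coupling of a 1,1-dibromoalkene (Negishi coupling) should occur at the less hindered C–Br bond, the one cis to the ring CH2 and remote from the branched ring carbon with its axial side arm, which sets the alkene geometry.

Step 20
Reactants: 30 the bromoalkene from step 19
Product: 32 (2Z)-enal with all three hydroxyls silylated, via vinyllithium 31 (not isolated)
Conditions: t-BuLi (2.2 equiv), Et2O/THF, −78 °C; then DMF, −78 to 0 °C; aq. NH4Cl
Reagents that add atoms: N,N-dimethylformamide, CN(C)C=O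
Why: Bromine–lithium exchange gives a configurationally stable α-methyl vinyllithium that is formylated with retention, placing CHO cis to the branched ring carbon.

Step 21
Reactants: 32 the silylated enal from step 20
Product: 33 (2Z)-2-[(2S,3R,4R)-4-hydroxy-2-(3-hydroxypropyl)-3-[(3E,7E,10R)-10-hydroxy-4,8,12-trimethyltrideca-3,7,11-trien-1-yl]-3,4-dimethylcyclohexylidene]propanal
Conditions: HF·pyridine, pyridine, THF, 0 °C to rt
Reagents that add atoms: none
Why: Buffered fluoride desilylation should remove the two tert-butyldimethylsilyl ethers and the triethylsilyl ether without acid- or base-induced isomerisation of the enal or ionisation of the allylic alcohol.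

**Compound list**

1 | 4-[tert-butyl(dimethyl)silyl]oxybutanal | CC(C)(C)[Si](C)(C)OCCCC=O | starting material
2 | 5-[tert-butyl(dimethyl)silyl]oxy-1-nitropentan-2-ol (racemic) | CC(C)(C)[Si](C)(C)OCCCC(O)C[N+](=O)[O-] | intermediate
3 | tert-butyl(dimethyl){[(4E)-5-nitropent-4-en-1-yl]oxy}silane | CC(C)(C)[Si](C)(C)OCCC/C=C/[N+](=O)[O-] | intermediate
4 | (2E)-6-[tert-butyl(dimethyl)silyl]oxy-2-nitrohex-2-en-1-ol | OC/C(=C\CCCO[Si](C)(C)C(C)(C)C)[N+](=O)[O-] | intermediate
5 | (2E)-6-[tert-butyl(dimethyl)silyl]oxy-2-nitrohex-2-en-1-yl acetate | CC(=O)OC/C(=C\CCCO[Si](C)(C)C(C)(C)C)[N+](=O)[O-] | intermediate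
6 | methyl 2-methyl-3-oxobutanoate | COC(=O)C(C)C(C)=O | starting material
7 | methyl (2R,3R)-2-acetyl-3-{3-[tert-butyl(dimethyl)silyl]oxypropyl}-2-methyl-4-nitropent-4-enoate | COC(=O)[C@](C(C)=O)(C)[C@@H](CCCO[Si](C)(C)C(C)(C)C)C(=C)[N+](=O)[O-] | intermediate
8 | methyl (1R,2R,3R)-2-{3-[tert-butyl(dimethyl)silyl]oxypropyl}-1-methyl-3-nitro-6-oxocyclohexane-1-carboxylate | COC(=O)[C@]1(C)[C@@H](CCCO[Si](C)(C)C(C)(C)C)[C@H]([N+](=O)[O-])CCC1=O | intermediate
9 | methyl (1R,2R,5R,6R)-6-{3-[tert-butyl(dimethyl)silyl]oxypropyl}-2-hydroxy-1,2-dimethyl-5-nitrocyclohexane-1-carboxylate (OH cis to the C1 methyl) | COC(=O)[C@]1(C)[C@@H](CCCO[Si](C)(C)C(C)(C)C)[C@H]([N+](=O)[O-])CC[C@@]1(C)O | intermediate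
10 | triethylsilyl ether of 9 | COC(=O)[C@]1(C)[C@@H](CCCO[Si](C)(C)C(C)(C)C)[C@H]([N+](=O)[O-])CC[C@@]1(C)O[Si](CC)(CC)CC | intermediate
11 | primary alcohol (CH2OH in place of CO2Me of 10) | OC[C@]1(C)[C@@H](CCCO[Si](C)(C)C(C)(C)C)[C@H]([N+](=O)[O-])CC[C@@]1(C)O[Si](CC)(CC)CC | intermediate
12 | aldehyde (CHO in place of CH2OH of 11) | O=C[C@]1(C)[C@@H](CCCO[Si](C)(C)C(C)(C)C)[C@H]([N+](=O)[O-])CC[C@@]1(C)O[Si](CC)(CC)CC | intermediate
13 | vinyl compound (CH=CH2 in place of CHO of 12) | C=C[C@]1(C)[C@@H](CCCO[Si](C)(C)C(C)(C)C)[C@H]([N+](=O)[O-])CC[C@@]1(C)O[Si](CC)(CC)CC | intermediate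
14 | 3-methylbut-2-enal | CC(C)=CC=O | starting material
15 | (4R)-2-methylhept-2-en-6-yn-4-ol | CC(C)=C[C@H](O)CC#C | intermediate
16 | tert-butyl(dimethyl){[(4R)-2-methylhept-2-en-6-yn-4-yl]oxy}silane | CC(C)=C[C@H](O[Si](C)(C)C(C)(C)C)CC#C | intermediate
17 | (E)-alkenyl(dimethyl)alane from 16 | CC(C)=C[C@H](O[Si](C)(C)C(C)(C)C)C/C(C)=C/[Al](C)C | intermediate
18 | tert-butyl{[(4R,6E)-7-iodo-2,6-dimethylhepta-2,6-dien-4-yl]oxy}dimethylsilane | CC(C)=C[C@H](O[Si](C)(C)C(C)(C)C)C/C(C)=C/I | intermediate
19 | (4-bromobut-1-yn-1-yl)trimethylsilane | C[Si](C)(C)C#CCCBr | starting material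
20 | [4-(trimethylsilyl)but-3-yn-1-yl]zinc bromide | C[Si](C)(C)C#CCC[Zn]Br | intermediate
21 | tert-butyl{[(4R,6E)-2,6-dimethyl-11-(trimethylsilyl)undeca-2,6-dien-10-yn-4-yl]oxy}dimethylsilane | CC(C)=C[C@H](O[Si](C)(C)C(C)(C)C)C/C(C)=C/CCC#C[Si](C)(C)C | intermediate
22 | tert-butyl{[(4R,6E)-2,6-dimethylundeca-2,6-dien-10-yn-4-yl]oxy}dimethylsilane | CC(C)=C[C@H](O[Si](C)(C)C(C)(C)C)C/C(C)=C/CCC#C | intermediate
23 | (E,E)-alkenyl(dimethyl)alane from 22 | CC(C)=C[C@H](O[Si](C)(C)C(C)(C)C)C/C(C)=C/CC/C(C)=C/[Al](C)C | intermediate
24 | tert-butyl{[(4R,6E,10E)-11-iodo-2,6,10-trimethylundeca-2,6,10-trien-4-yl]oxy}dimethylsilane | CC(C)=C[C@H](O[Si](C)(C)C(C)(C)C)C/C(C)=C/CC/C(C)=C/I | intermediate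
25 | B-alkyl-9-borabicyclo[3.3.1]nonane from 13 (boron on the terminal carbon of the former vinyl group) | B1(CC[C@]3(C)[C@@H](CCCO[Si](C)(C)C(C)(C)C)[C@H]([N+](=O)[O-])CC[C@@]3(C)O[Si](CC)(CC)CC)C2CCCC1CCC2 | intermediate
26 | coupled nitro compound (ring of 13 with the full silylated side chain) | CC(C)=C[C@H](O[Si](C)(C)C(C)(C)C)C/C(C)=C/CC/C(C)=C/CC[C@]1(C)[C@@H](CCCO[Si](C)(C)C(C)(C)C)[C@H]([N+](=O)[O-])CC[C@@]1(C)O[Si](CC)(CC)CC | intermediate
27 | sodium nitronate of 26 | CC(C)=C[C@H](O[Si](C)(C)C(C)(C)C)C/C(C)=C/CC/C(C)=C/CC[C@]1(C)[C@@H](CCCO[Si](C)(C)C(C)(C)C)C(=[N+]([O-])[O-])CC[C@@]1(C)O[Si](CC)(CC)CC.[Na+] | intermediate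
28 | ring ketone (C=O in place of CH–NO2 of 26) | CC(C)=C[C@H](O[Si](C)(C)C(C)(C)C)C/C(C)=C/CC/C(C)=C/CC[C@]1(C)[C@@H](CCCO[Si](C)(C)C(C)(C)C)C(=O)CC[C@@]1(C)O[Si](CC)(CC)CC | intermediate
29 | dibromomethylidene compound | CC(C)=C[C@H](O[Si](C)(C)C(C)(C)C)C/C(C)=C/CC/C(C)=C/CC[C@]1(C)[C@@H](CCCO[Si](C)(C)C(C)(C)C)C(=C(Br)Br)CC[C@@]1(C)O[Si](CC)(CC)CC | intermediate
30 | (Z)-1-bromoethylidene compound | CC(C)=C[C@H](O[Si](C)(C)C(C)(C)C)C/C(C)=C/CC/C(C)=C/CC[C@]1(C)[C@@H](CCCO[Si](C)(C)C(C)(C)C)/C(=C(/C)Br)CC[C@@]1(C)O[Si](CC)(CC)CC | intermediate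
31 | vinyllithium from 30 | CC(C)=C[C@H](O[Si](C)(C)C(C)(C)C)C/C(C)=C/CC/C(C)=C/CC[C@]1(C)[C@@H](CCCO[Si](C)(C)C(C)(C)C)/C(=C(/C)[Li])CC[C@@]1(C)O[Si](CC)(CC)CC | intermediate
32 | (2Z)-enal, tris-silyl ether of the target | CC(C)=C[C@H](O[Si](C)(C)C(C)(C)C)C/C(C)=C/CC/C(C)=C/CC[C@]1(C)[C@@H](CCCO[Si](C)(C)C(C)(C)C)/C(=C(/C)C=O)CC[C@@]1(C)O[Si](CC)(CC)CC | intermediate
33 | (2Z)-2-[(2S,3R,4R)-4-hydroxy-2-(3-hydroxypropyl)-3-[(3E,7E,10R)-10-hydroxy-4,8,12-trimethyltrideca-3,7,11-trien-1-yl]-3,4-dimethylcyclohexylidene]propanal | CC(C)=C[C@H](O)C/C(C)=C/CC/C(C)=C/CC[C@]1(C)[C@@H](CCCO)/C(=C(/C)C=O)CC[C@@]1(C)O | target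

**Step count and risks**

Total step count: 21. Longest linear sequence: 15 steps (steps 1–9, then 16–21); the side-chain branch (steps 10–15) joins at step 16.

Steps most likely to fail:

1. Step 4. The diastereoselectivity at the quaternary carbon may erode through reversible Michael addition during the DBU stage, and the aliphatic nitroallyl acetate may deconjugate or oligomerise under base before it is trapped. The fallback sets out from 3 and 6 and separates the events. Thiourea-catalysed Michael addition of 6 to the simple nitroalkene 3 (catalyst enantiomer matched to the required configuration) should give methyl (2R,3R)-2-acetyl-6-[tert-butyl(dimethyl)silyl]oxy-2-methyl-3-(nitromethyl)hexanoate F1, which is isolated so that diastereomers can be removed. A Henry reaction with aqueous formaldehyde and catalytic Et3N gives the hydroxymethylated nitro compound F2. Acetylation gives the acetate F3, and brief treatment with DBU causes E1cB loss of acetate to 7 and ring closure. The fallback returns to the route at 8.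

2. Step 18. Olefination of the hindered, α-branched ketone may be slow and lose out to enolisation, with epimerisation of the adjacent ring CH. The fallback sets out from 28. Addition of CH2=C(CH3)MgBr in the presence of CeCl3 gives the tertiary allylic alcohol F4. Oxidative 1,3-transposition with pyridinium chlorochromate, C5H5NH[CrO3Cl] (Babler–Dauben oxidation), converts it directly into the enal, which is separated from its geometric isomer by chromatography. The fallback returns at 32.

3. Step 19. Oxidative addition may discriminate poorly between the two C–Br bonds, or a second methylation may follow, giving the wrong or a mixed alkene geometry. The fallback sets out from 29 and reverses the order of the two substitutions. Kinetic bromine–lithium exchange with n-BuLi at −105 °C, which is expected to favour the more hindered bromine, followed by DMF gives the (E)-2-bromo enal F5. Stille methylation with Me4Sn and Pd(PPh3)4, with retention, then replaces the remaining bromine. The fallback returns at 32.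

Further compounds
F1 | step 4 | methyl (2R,3R)-2-acetyl-6-[tert-butyl(dimethyl)silyl]oxy-2-methyl-3-(nitromethyl)hexanoate | COC(=O)[C@](C(C)=O)(C)[C@@H](CCCO[Si](C)(C)C(C)(C)C)C[N+](=O)[O-]
F2 | step 4 | methyl (2R,3R)-2-acetyl-6-[tert-butyl(dimethyl)silyl]oxy-3-(2-hydroxy-1-nitroethyl)-2-methylhexanoate (epimers at the nitro carbon) | COC(=O)[C@](C(C)=O)(C)[C@@H](CCCO[Si](C)(C)C(C)(C)C)C(CO)[N+](=O)[O-]
F3 | step 4 | acetate of F2 | COC(=O)[C@](C(C)=O)(C)[C@@H](CCCO[Si](C)(C)C(C)(C)C)C(COC(C)=O)[N+](=O)[O-]
F4 | step 18 | tertiary allylic alcohol from isopropenyl addition to 28 (carbinol configuration not defined) | CC(C)=C[C@H](O[Si](C)(C)C(C)(C)C)C/C(C)=C/CC/C(C)=C/CC[C@]1(C)[C@@H](CCCO[Si](C)(C)C(C)(C)C)C(O)(C(C)=C)CC[C@@]1(C)O[Si](CC)(CC)CC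
F5 | step 19 | (E)-2-bromo enal (CHO cis to the branched ring carbon) | CC(C)=C[C@H](O[Si](C)(C)C(C)(C)C)C/C(C)=C/CC/C(C)=C/CC[C@]1(C)[C@@H](CCCO[Si](C)(C)C(C)(C)C)/C(=C(/Br)C=O)CC[C@@]1(C)O[Si](CC)(CC)CC
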